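**Retrosynthetic overview**

1. Numbering: tetralin C1 carries the guaiacyl ring C, C2 and C3 carry the CH2OH groups, C4 is the benzylic CH2; ring A is the fused benzene ring (C4a–C8a; OMe at C5 and C6, OH at C7); ring B is the saturated six-membered ring.
2. Last events: hydrogenolysis of a benzyl ether (ring C phenol) and LiAlH4 reduction of a C2,C3 dimethyl diester to the two CH2OH groups.
3. Key disconnection C3–C4, closing ring B, the only ring that is made (rings A and C are bought). The enabling feature is that the C7 hydroxyl of ring A is para to C4a: once C4 carries a pivalate, cleavage of the C7 silyl ether turns C4 into the exocyclic methylene of a ring A p-quinone methide. C3, α to an ester and activated by a formyl group that is taken up and given back in the same flask, adds to it. Because C2 and C3 are both α to esters, the C2-epimeric open-chain diester converges under methoxide on the all-trans (1R,2S,3S) ring.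
4. The open-chain diester comes from C2–C3 alkylation (methyl bromoacetate) of a 3,3-diarylpropanoate. Its C1 stereocentre, the only one set by a reagent, comes from rhodium/(S)-BINAP 1,4-addition of the ring C boronic acid to a ring A cinnamate.
5. The ring A cinnamate comes from 3-hydroxy-4,5-dimethoxybenzaldehyde by silylation, hemiaminal-directed ortho-lithiation with formaldehyde capture (this carbon becomes C4), Wittig olefination and pivaloylation.

Key step: step 7

Assumption: in step 5 the (S)-BINAP rhodium complex is taken to bind the (E)-enoate on its α-si face, as in the usual quadrant picture for enones; this face gives R at C1. Should the sense be opposite, (R)-BINAP is used and nothing else changes.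

**Route**

Step 1
Reactants: 1 3-hydroxy-4,5-dimethoxybenzaldehyde
Product: 2 3,4-dimethoxy-5-[(triisopropylsilyl)oxy]benzaldehyde
Conditions: iPr3SiCl, imidazole, DMF, rt
Reagents that add atoms: triisopropylsilyl chloride, CC(C)[Si](Cl)(C(C)C)C(C)C
Why: O-silylation of the phenol; the bulky, non-coordinating triisopropylsilyl ether should resist butyllithium, enolates and neutral aqueous rhodium catalysis, keeps the lithiation of step 2 away from its own ortho position and is the fluoride-labile trigger that step 7 needs.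

Step 2
Reactants: 2 3,4-dimethoxy-5-[(triisopropylsilyl)oxy]benzaldehyde
Product: 4 4,5-dimethoxy-6-[(triisopropylsilyl)oxy]-1,3-dihydro-2-benzofuran-1-ol (cyclic lactol tautomer of the ortho-hydroxymethyl aldehyde), via ortho-lithiated lithium hemiaminal 3 (not isolated)
Conditions: Me2NCH2CH2NHMe, n-BuLi, THF, −20 °C; then n-BuLi (3 equiv), −20 → 0 °C; then (CH2O)n, −40 °C → rt; H2O
Reagents that add atoms: formaldehyde (from paraformaldehyde), C=O
Why: Directed ortho-metalation with in situ protection of the aldehyde: the lithium amide adds to the formyl group, the lithium hemiaminal directs butyllithium to the ring position flanked by it and by the neighbouring methoxy group (cooperative coordination, the other ortho position being shielded by the silyl ether), and the aryllithium is hydroxymethylated by formaldehyde so that hydrolysis returns the aldehyde, which closes onto the new CH2OH as the lactol; the carbon introduced here becomes C4.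

Step 3
Reactants: 4 4,5-dimethoxy-6-[(triisopropylsilyl)oxy]-1,3-dihydro-2-benzofuran-1-ol
Product: 5 methyl (2E)-3-{2-(hydroxymethyl)-3,4-dimethoxy-5-[(triisopropylsilyl)oxy]phenyl}prop-2-enoate
Conditions: Ph3P=CHCO2Me, PhCO2H (cat.), toluene, 80 °C
Reagents that add atoms: methyl (triphenyl-λ5-phosphanylidene)acetate, COC(=O)C=P(c1ccccc1)(c1ccccc1)c1ccccc1
Why: Wittig reaction on the open hydroxy-aldehyde tautomer of the lactol; the stabilised ylide should give the (E)-enoate, and the neutral to weakly acidic medium keeps the benzylic alcohol un-ionised so that it does not add back to the enoate (oxa-Michael closure needs base).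

Step 4
Reactants: 5 methyl (2E)-3-{2-(hydroxymethyl)-3,4-dimethoxy-5-[(triisopropylsilyl)oxy]phenyl}prop-2-enoate
Product: 6 methyl (2E)-3-{2-[(pivaloyloxy)methyl]-3,4-dimethoxy-5-[(triisopropylsilyl)oxy]phenyl}prop-2-enoate
Conditions: t-BuCOCl, pyridine, DMAP (cat.), CH2Cl2, 0 °C → rt
Reagents that add atoms: pivaloyl chloride, CC(C)(C)C(Cl)=O
Why: Acylation of the primary benzylic alcohol; the pivalate has no α-hydrogen and a hindered carbonyl, so it should pass through the enolate steps as a protecting group and then act as the nucleofuge at C4 in step 7.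

Step 5
Reactants: 6 methyl (2E)-3-{2-[(pivaloyloxy)methyl]-3,4-dimethoxy-5-[(triisopropylsilyl)oxy]phenyl}prop-2-enoate; 7 [4-(benzyloxy)-3-methoxyphenyl]boronic acid
Product: 8 methyl (3R)-3-[4-(benzyloxy)-3-methoxyphenyl]-3-{2-[(pivaloyloxy)methyl]-3,4-dimethoxy-5-[(triisopropylsilyl)oxy]phenyl}propanoate
Conditions: [Rh(OH)((S)-BINAP)]2 (3 mol% Rh), dioxane/H2O 10:1, 50 °C
Reagents that add atoms: none
Why: Hayashi–Miyaura reaction (rhodium-catalysed asymmetric 1,4-addition of an arylboronic acid to an enoate): transmetalation gives an aryl–rhodium species that inserts the (E)-enoate on the enantioface selected by (S)-BINAP (catalyst control, giving R at C1), hydrolysis of the rhodium enolate releases 8, and the hydroxo complex needs no added base, which spares the silyl ether and the pivalate.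

Step 6
Reactants: 8 methyl (3R)-3-[4-(benzyloxy)-3-methoxyphenyl]-3-{2-[(pivaloyloxy)methyl]-3,4-dimethoxy-5-[(triisopropylsilyl)oxy]phenyl}propanoate
Product: 9 dimethyl 2-{(R)-[4-(benzyloxy)-3-methoxyphenyl]{2-[(pivaloyloxy)methyl]-3,4-dimethoxy-5-[(triisopropylsilyl)oxy]phenyl}methyl}butanedioate (both C2 epimers)
Conditions: LiN(iPr)2, THF, −78 °C; then BrCH2CO2Me, −78 → −30 °C
Reagents that add atoms: methyl bromoacetate, COC(=O)CBr
Why: Enolate alkylation: kinetic deprotonation at the only enolisable position (C2) and SN2 reaction with the bromoacetate form the C2–C3 bond and bring in both carboxyl carbons; the new C2 centre is formed as a mixture on purpose, since step 7 equilibrates it.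

Step 7
Reactants: 9 dimethyl 2-{(R)-[4-(benzyloxy)-3-methoxyphenyl]{2-[(pivaloyloxy)methyl]-3,4-dimethoxy-5-[(triisopropylsilyl)oxy]phenyl}methyl}butanedioate (both C2 epimers)
Product: 13 dimethyl (1R,2S,3S)-1-[4-(benzyloxy)-3-methoxyphenyl]-7-hydroxy-5,6-dimethoxy-1,2,3,4-tetrahydronaphthalene-2,3-dicarboxylate, via C3-formyl succinate enolate 10 (not isolated), via ring A p-quinone methide 11 (not isolated), via C3-formyl tetralin 12 (not isolated)
Conditions: LiN(iPr)2 (1.2 equiv), THF, −78 °C; HCO2Me (3 equiv), −78 → 0 °C; Bu4NF (1.5 equiv), 0 °C → rt; then NaOMe, MeOH, 50 °C; aq NH4Cl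
Reagents that add atoms: none
Why: Kinetic deprotonation of 9 occurs at the unhindered C3 methylene and Claisen condensation with methyl formate gives the stabilised enolate of 10, the only formylation product that can persist because a formyl group on the C2 methine could not be held as an enolate and would be returned by retro-Claisen cleavage; fluoride then cleaves the C7 silyl ether and the phenoxide, para to C4a, expels pivalate from C4 (1,6-elimination) to give p-quinone methide 11. The enolate carbon C3 adds to the exocyclic methylene C4 of 11, an intramolecular 1,6-conjugate addition whose closest known relatives are the capture of fluoride-released quinone methides and the 1,6-addition of 1,3-dicarbonyl enolates to p-quinone methides; this closes ring B in a 6-endo-trig (enol-exo) mode and rearomatises ring A to give 12. Methoxide then removes the formyl group from the now quaternary C3 as methyl formate (retro-Claisen), which makes the ring closure irreversible and returns the formate that was taken up. C2 and C3 are both α to ester carbonyls and equilibrate through their enolates to the diester in which the C1 aryl, C2 ester and C3 ester groups are all pseudo-equatorial (1,2-trans, 2,3-trans), so the fixed C1 centre alone dictates 2S,3S (thermodynamic control) and both C2 epimers of 9 and every isomer of 10 and 12 should converge on 13. The selectivities needed are C3 over C2 as the nucleophile, C- over O-attack and ring closure over capture of 11 by outside nucleophiles: only C3 carries the formyl activation, O-attack would need an eight-membered ring, and the six-ring closure should outrun methoxide, fluoride or water. C1 is not at risk because it is meta to the C7 oxygen and cannot become part of the quinone methide.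

Step 8
Reactants: 13 dimethyl (1R,2S,3S)-1-[4-(benzyloxy)-3-methoxyphenyl]-7-hydroxy-5,6-dimethoxy-1,2,3,4-tetrahydronaphthalene-2,3-dicarboxylate
Product: 14 [(1R,2S,3S)-1-[4-(benzyloxy)-3-methoxyphenyl]-7-hydroxy-5,6-dimethoxy-1,2,3,4-tetrahydronaphthalene-2,3-diyl]dimethanol
Conditions: LiAlH4, THF, 0 → 50 °C; aq NaOH work-up
Reagents that add atoms: none
Why: Hydride reduction of both esters to primary alcohols (the phenol is carried as its aluminate); the conditions are not equilibrating and the all-trans array is the stable one in any case, so the (1R,2S,3S) configuration should be kept.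

Step 9
Reactants: 14 [(1R,2S,3S)-1-[4-(benzyloxy)-3-methoxyphenyl]-7-hydroxy-5,6-dimethoxy-1,2,3,4-tetrahydronaphthalene-2,3-diyl]dimethanol
Product: 15 (1R,2S,3S)-1-(4-hydroxy-3-methoxyphenyl)-2,3-bis(hydroxymethyl)-5,6-dimethoxy-1,2,3,4-tetrahydronaphthalen-7-ol (target)
Conditions: H2 (1 atm), Pd/C, MeOH/EtOAc, rt
Reagents that add atoms: none
Why: Hydrogenolysis of the benzyl aryl ether over palladium frees the ring C phenol; no other benzylic C–O bond is present and no stereocentre is touched.

**Compound list**

1 | 3-hydroxy-4,5-dimethoxybenzaldehyde | COc1cc(C=O)cc(O)c1OC | starting material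
2 | 3,4-dimethoxy-5-[(triisopropylsilyl)oxy]benzaldehyde | COc1cc(C=O)cc(O[Si](C(C)C)(C(C)C)C(C)C)c1OC | intermediate
3 | lithium hemiaminal of 2 with N,N,N′-trimethylethylenediamine, lithiated at the ring carbon between the hemiaminal and the methoxy group (formed in the flask) | CN(C)CCN(C)C(O[Li])c1cc(O[Si](C(C)C)(C(C)C)C(C)C)c(OC)c(OC)c1[Li] | intermediate
4 | 4,5-dimethoxy-6-[(triisopropylsilyl)oxy]-1,3-dihydro-2-benzofuran-1-ol (lactol of 2-(hydroxymethyl)-3,4-dimethoxy-5-[(triisopropylsilyl)oxy]benzaldehyde; lactol carbon unassigned) | OC1OCc2c(OC)c(OC)c(O[Si](C(C)C)(C(C)C)C(C)C)cc21 | intermediate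
5 | methyl (2E)-3-{2-(hydroxymethyl)-3,4-dimethoxy-5-[(triisopropylsilyl)oxy]phenyl}prop-2-enoate | COC(=O)/C=C/c1cc(O[Si](C(C)C)(C(C)C)C(C)C)c(OC)c(OC)c1CO | intermediate
6 | methyl (2E)-3-{2-[(pivaloyloxy)methyl]-3,4-dimethoxy-5-[(triisopropylsilyl)oxy]phenyl}prop-2-enoate | COC(=O)/C=C/c1cc(O[Si](C(C)C)(C(C)C)C(C)C)c(OC)c(OC)c1COC(=O)C(C)(C)C | intermediate
7 | [4-(benzyloxy)-3-methoxyphenyl]boronic acid | COc1cc(B(O)O)ccc1OCc1ccccc1 | starting material
8 | methyl (3R)-3-[4-(benzyloxy)-3-methoxyphenyl]-3-{2-[(pivaloyloxy)methyl]-3,4-dimethoxy-5-[(triisopropylsilyl)oxy]phenyl}propanoate | COC(=O)C[C@H](c1ccc(OCc2ccccc2)c(OC)c1)c1cc(O[Si](C(C)C)(C(C)C)C(C)C)c(OC)c(OC)c1COC(=O)C(C)(C)C | intermediate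
9 | dimethyl 2-{(R)-[4-(benzyloxy)-3-methoxyphenyl]{2-[(pivaloyloxy)methyl]-3,4-dimethoxy-5-[(triisopropylsilyl)oxy]phenyl}methyl}butanedioate (both C2 epimers) | COC(=O)CC(C(=O)OC)[C@H](c1ccc(OCc2ccccc2)c(OC)c1)c1cc(O[Si](C(C)C)(C(C)C)C(C)C)c(OC)c(OC)c1COC(=O)C(C)(C)C | intermediate
10 | 3-formyl derivative of 9, present as its enolate (drawn as the neutral aldehyde; formed in the flask) | COC(=O)C(C=O)C(C(=O)OC)[C@H](c1ccc(OCc2ccccc2)c(OC)c1)c1cc(O[Si](C(C)C)(C(C)C)C(C)C)c(OC)c(OC)c1COC(=O)C(C)(C)C | intermediate
11 | ring A p-quinone methide: C7 carbonyl, exocyclic C4 methylene on C4a, formyl succinate side chain on C8a (formed in the flask) | COC(=O)C(C=O)C(C(=O)OC)[C@H](c1ccc(OCc2ccccc2)c(OC)c1)C1=CC(=O)C(OC)=C(OC)C1=C | intermediate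
12 | dimethyl (1R)-1-[4-(benzyloxy)-3-methoxyphenyl]-3-formyl-7-hydroxy-5,6-dimethoxy-1,2,3,4-tetrahydronaphthalene-2,3-dicarboxylate (isomer mixture at C2 and C3; formed in the flask) | COc1cc([C@@H]2c3cc(O)c(OC)c(OC)c3CC(C=O)(C(=O)OC)C2C(=O)OC)ccc1OCc1ccccc1 | intermediate
13 | dimethyl (1R,2S,3S)-1-[4-(benzyloxy)-3-methoxyphenyl]-7-hydroxy-5,6-dimethoxy-1,2,3,4-tetrahydronaphthalene-2,3-dicarboxylate | COc1cc([C@@H]2c3cc(O)c(OC)c(OC)c3C[C@H](C(=O)OC)[C@H]2C(=O)OC)ccc1OCc1ccccc1 | intermediate
14 | [(1R,2S,3S)-1-[4-(benzyloxy)-3-methoxyphenyl]-7-hydroxy-5,6-dimethoxy-1,2,3,4-tetrahydronaphthalene-2,3-diyl]dimethanol | COc1cc([C@@H]2c3cc(O)c(OC)c(OC)c3C[C@H](CO)[C@H]2CO)ccc1OCc1ccccc1 | intermediate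
15 | (1R,2S,3S)-1-(4-hydroxy-3-methoxyphenyl)-2,3-bis(hydroxymethyl)-5,6-dimethoxy-1,2,3,4-tetrahydronaphthalen-7-ol | COc1cc([C@@H]2c3cc(O)c(OC)c(OC)c3C[C@H](CO)[C@H]2CO)ccc1O | target

**Step count and risks**

Total step count: 9. Longest linear sequence: 9 steps (1 to 15); boronic acid 7 is bought.

Steps most likely to fail:

Step 7 (key step). The quinone methide may be consumed unproductively (capture by methoxide, fluoride or water, or oligomerisation) if formylation at C3 is incomplete when the phenol is unmasked, and equilibration of C2 and C3 may stop short of a single isomer. The fallback sets out from 9 and returns at 13, using a classical enolate alkylation instead of the quinone methide. Me3SiBr in CH2Cl2 at −20 °C should convert the electron-rich benzylic pivalate into dimethyl 2-{(R)-[4-(benzyloxy)-3-methoxyphenyl]{2-(bromomethyl)-3,4-dimethoxy-5-[(triisopropylsilyl)oxy]phenyl}methyl}butanedioate F1. LiN(SiMe3)2 in THF at −78 °C should then form the kinetic ester enolate at the C3 methylene, which closes ring B by intramolecular SN2 displacement (6-exo-tet) to give dimethyl (1R)-1-[4-(benzyloxy)-3-methoxyphenyl]-5,6-dimethoxy-7-[(triisopropylsilyl)oxy]-1,2,3,4-tetrahydronaphthalene-2,3-dicarboxylate F2 as an isomer mixture. NaOMe in MeOH at 50 °C should equilibrate C2 and C3 to the all-trans diester and cleave the aryl silyl ether, giving 13.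

Step 5. Insertion of the hindered, electron-rich, ortho-substituted enoate may be slow, so that protodeboronation of 7 wins, and the facial selectivity may be insufficient. The fallback sets out from 4 and returns at 8, replacing catalyst control by an auxiliary. Wittig reaction of lactol 4 with (4S)-4-phenyl-3-[(triphenyl-λ5-phosphanylidene)acetyl]-1,3-oxazolidin-2-one should give (4S)-3-[(2E)-3-{2-(hydroxymethyl)-3,4-dimethoxy-5-[(triisopropylsilyl)oxy]phenyl}prop-2-enoyl]-4-phenyl-1,3-oxazolidin-2-one F3. Pivaloylation as in step 4 gives its pivalate (4S)-3-[(2E)-3-{2-[(pivaloyloxy)methyl]-3,4-dimethoxy-5-[(triisopropylsilyl)oxy]phenyl}prop-2-enoyl]-4-phenyl-1,3-oxazolidin-2-one F4. Conjugate addition of [4-(benzyloxy)-3-methoxyphenyl]magnesium bromide with CuBr·SMe2 to the magnesium-chelated s-cis imide, anti to the auxiliary phenyl group, should give (4S)-3-[(3R)-3-[4-(benzyloxy)-3-methoxyphenyl]-3-{2-[(pivaloyloxy)methyl]-3,4-dimethoxy-5-[(triisopropylsilyl)oxy]phenyl}propanoyl]-4-phenyl-1,3-oxazolidin-2-one F5. Transesterification with MeOMgBr in MeOH/THF at 0 °C removes the auxiliary and gives 8.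

Step 2. Capture of the hindered aryllithium by sparingly soluble paraformaldehyde may be inefficient (proton return to 2, formaldehyde consumed by excess butyllithium), and some metalation next to the silyl ether would add an isomer that is hard to remove at the lactol stage. The fallback sets out from 2 and returns at 4, replacing carbanion hydroxymethylation by halogenation and cross-coupling. The same hemiaminal-directed lithiation is quenched with I2, an efficient trap, to give 2-iodo-3,4-dimethoxy-5-[(triisopropylsilyl)oxy]benzaldehyde F6, which can be purified from any regioisomer. Stille coupling with Bu3SnCH2OH (Pd(PPh3)4, dioxane, 90 °C) should then install the hydroxymethyl group, and the hydroxy aldehyde closes to lactol 4.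

Further compounds
F1 | step 7 | dimethyl 2-{(R)-[4-(benzyloxy)-3-methoxyphenyl]{2-(bromomethyl)-3,4-dimethoxy-5-[(triisopropylsilyl)oxy]phenyl}methyl}butanedioate (both C2 epimers) | COC(=O)CC(C(=O)OC)[C@H](c1ccc(OCc2ccccc2)c(OC)c1)c1cc(O[Si](C(C)C)(C(C)C)C(C)C)c(OC)c(OC)c1CBr
F2 | step 7 | dimethyl (1R)-1-[4-(benzyloxy)-3-methoxyphenyl]-5,6-dimethoxy-7-[(triisopropylsilyl)oxy]-1,2,3,4-tetrahydronaphthalene-2,3-dicarboxylate (isomer mixture at C2 and C3) | COc1cc([C@@H]2c3cc(O[Si](C(C)C)(C(C)C)C(C)C)c(OC)c(OC)c3CC(C(=O)OC)C2C(=O)OC)ccc1OCc1ccccc1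
F3 | step 5 | (4S)-3-[(2E)-3-{2-(hydroxymethyl)-3,4-dimethoxy-5-[(triisopropylsilyl)oxy]phenyl}prop-2-enoyl]-4-phenyl-1,3-oxazolidin-2-one | O=C(/C=C/c1cc(O[Si](C(C)C)(C(C)C)C(C)C)c(OC)c(OC)c1CO)N1[C@@H](c2ccccc2)COC1=O
F4 | step 5 | (4S)-3-[(2E)-3-{2-[(pivaloyloxy)methyl]-3,4-dimethoxy-5-[(triisopropylsilyl)oxy]phenyl}prop-2-enoyl]-4-phenyl-1,3-oxazolidin-2-one | O=C(/C=C/c1cc(O[Si](C(C)C)(C(C)C)C(C)C)c(OC)c(OC)c1COC(=O)C(C)(C)C)N1[C@@H](c2ccccc2)COC1=O
F5 | step 5 | (4S)-3-[(3R)-3-[4-(benzyloxy)-3-methoxyphenyl]-3-{2-[(pivaloyloxy)methyl]-3,4-dimethoxy-5-[(triisopropylsilyl)oxy]phenyl}propanoyl]-4-phenyl-1,3-oxazolidin-2-one | O=C(C[C@H](c1ccc(OCc2ccccc2)c(OC)c1)c1cc(O[Si](C(C)C)(C(C)C)C(C)C)c(OC)c(OC)c1COC(=O)C(C)(C)C)N1[C@@H](c2ccccc2)COC1=O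
F6 | step 2 | 2-iodo-3,4-dimethoxy-5-[(triisopropylsilyl)oxy]benzaldehyde | COc1c(OC)c(O[Si](C(C)C)(C(C)C)C(C)C)cc(C=O)c1I
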